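(The numbers in the tables are calculated for substances that don't exist; the scatter is artificial.)

The chemist who made the forecast and a colleague at the next bench disagree about the flasks autumn to spring, in which the charge of added ligand rises from one to the next and the other charges stay the same.

| flask | substrate | reagent | free catalyst | added ligand | remark | time |
|---|---|---|---|---|---|---|
| violet | 0.020 M | 0.026 M | 4.5 mM | 0.30 mM | run made earlier |  |
| ochre | 0.010 M | 0.026 M | 3 mM | 0.30 mM | run made earlier |  |
| autumn | 0.020 M | 0.0260 M | 3.0 mM | 0.30 mM |  | 8.0 h |
| midnight | 0.020 M | 0.0260 M | 3.0 mM | 0.60 mM |  | 8.0 h |
| summer | 0.020 M | 0.0260 M | 3.0 mM | 1.2 mM |  | 8.0 h |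
| noon | 0.020 M | 0.0260 M | 3.0 mM | 2.5 mM |  | 8.0 h |
| spring | 0.020 M | 0.0260 M | 3.0 mM | 5.0 mM |  | 8.0 h |

| run | time / h | product / % | substrate / % |
|---|---|---|---|
| violet | 0.250 | 4.0 | 78.9 |
| violet | 0.667 | 13.0 | 66.6 |
| violet | 1.33 | 28.0 | 53.8 |
| violet | 2.00 | 40.8 | 40.6 |
| violet | 3.00 | 57.2 | 25.1 |
| ochre | 0.250 | 3.0 | 79.2 |
| ochre | 0.667 | 13.3 | 65.1 |
| ochre | 1.33 | 31.7 | 48.1 |
| ochre | 2.00 | 47.7 | 35.2 |
| ochre | 3.00 | 65.3 | 19.1 |

(each reading ± 0.5 percentage points)

- the earlier runs were read with a standard deviation of 0.5 percentage points
- steps thought possible: catalyst intermediate A -> catalyst intermediate B; catalyst intermediate C -> free catalyst + product; substrate + free catalyst <-> catalyst intermediate A; free catalyst + added ligand <-> idle complex; reagent + catalyst intermediate B <-> catalyst intermediate C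
- "hardly changes" means that all values lie within two and a half points (for a concentration: within two and a half percent of the largest)
- no earlier run changes the charge of added ligand; that part of a forecast is a guess

* amount of product at the end, in percent of the substrate charged for autumn, midnight, summer, noon, spring, in this order
* how that number moves from the first to the last of them (hardly changes / rises all the way / falls, then rises / falls all the way / rises, then falls)

Both start from the same gap. In the violet run at 2.00 h, product and substrate together make 81.4% of the substrate charged, so 3.72 mM of substrate is sitting on the catalyst, out of 4.5 mM of catalyst charged. The colleague works with what is left, not with what is held: that is 17.3% of the catalyst charged, as a reading, and she calls it the free share, the part of the catalyst carrying no substrate. Violet has the same substrate charge as the new flasks but more catalyst, and she carries this reading over to them.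

The forecast says “Added ligand traps only free catalyst, which is scarce, so it acts like a competitor raising Km”. It guesses a Kd, the dissociation constant of the idle complex, around 1 mM or somewhat tighter and gives 92%, 90%, 85%, 74% and 58%, a row that falls all the way.

The colleague answers that no earlier run changes the ligand, so any Kd is a guess, and she argues from the round instead. A round of the catalyst is a string of waits, and the free share is the part of the round spent waiting free. In the steps thought possible, added ligand meets free catalyst and no intermediate. The wait while free therefore lengthens by the factor 1 + c(added ligand)/Kd, and the whole round by 1 + free share × c(added ligand)/Kd. With a Kd of 1 mM, spring carries 5 Kd of ligand and, by her reckoning, its round stretches by 1.87. Her own bet differs from the forecast: she takes a Kd near spring's charge, which adds 17.3% to spring's round and gives a shallow fall.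

The simulation gives 84.0%, 83.7%, 83.1%, 81.8% and 79.4%, a row that falls all the way. In autumn at 4.00 h, catalyst intermediate B, the resting state, holds 72.5% of the catalyst and free catalyst 19.9%.

    catalyst intermediate A → catalyst intermediate B (k = 1.10 /min)
    catalyst intermediate C → free catalyst + product (k = 0.200 /min)
    substrate + free catalyst ⇌ catalyst intermediate A (K = 80.0 /M, k = 9.00 /M/min)
    free catalyst + added ligand ⇌ idle complex, settled at all times (K = 150 /M)
    reagent + catalyst intermediate B ⇌ catalyst intermediate C (K = 6.40 /M, k = 5.90 /M/min)

Without the binding of free catalyst and added ligand, the change from autumn to spring is 0 percentage points instead of −4.6 points. With the free share and the true binding constant, the round stretches by 1.13 in spring and 1.06 in noon. Taken on autumn's pace between 4.00 h and 8.00 h, those factors put spring at 77.1% against 79.4% and noon at 80.3% against 81.8%. The trapping view has its ground where substrate is gone: in spring at 80.0 h, with substrate at 0%, the idle complex holds 36.9% of the catalyst.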